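(Readings and results were computed for an exercise, and the scatter is random.)

I was asked how far the substrate in the flask had reacted at 30 h, and how much of the unused partner was then free.

| flask | substrate | partner | remark | time |
|---|---|---|---|---|
| noon | 0.28 M (fed, over 2.5 h) | 0.30 M | run made earlier |  |
| autumn | 0.44 M (fed, over 2.5 h) | 0.30 M | run made earlier |  |
| flask | 0.20 M (fed, over 2.5 h) | 0.300 M |  | 30 h |

| run | time / h | substrate / % | mono adduct / % |
|---|---|---|---|
| noon | 3.00 | 39 | 27 |
| noon | 4.00 | 28 | 32 |
| noon | 6.00 | 31 | 31 |
| noon | 10.0 | 26 | 31 |
| noon | 15.0 | 24 | 33 |
| noon | 25.0 | 29 | 30 |
| noon | 40.0 | 25 | 32 |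
| autumn | 3.00 | 52 | 24 |
| autumn | 4.00 | 48 | 25 |
| autumn | 6.00 | 51 | 26 |
| autumn | 10.0 | 48 | 23 |
| autumn | 15.0 | 49 | 31 |
| autumn | 25.0 | 48 | 25 |
| autumn | 40.0 | 50 | 27 |

(standard deviation of a reading: 2 percentage points)

* part of the substrate that has reacted at 30 h
* share of the unused partner that is free and not bound as idle adduct, at 30 h

- the earlier runs do not show how much of partner is bound; that part of a forecast is a guess

I held the flask against the noon run: the partner and the dosing time are equal, but the flask has less substrate, so it has more partner per substrate. From 10.0 h on, the substrate readings of both earlier runs stood flat within their scatter. I supposed that the partner charged ends on the substrate, one or two to each, and that gave a balance. I called two minus the equivalents of partner to substrate the shortfall: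

shortfall = 2 × share left + stopped share

Averaging the readings from 10.0 h on, the share left was 26.0% in the noon run and 48.8% in the autumn run. The balance then gave:

noon: 40.9%; autumn: 34.3%

Their mean, 37.6%, was my stopped share, the part of the charged substrate that ends with one partner on it. Supposing the same stopped share and the same balance for the flask, I reckoned:

shortfall 0.500; share left 6.21%; reacted 93.8%

This reckoning was mine and said nothing about free partner. The forecast differed: 84% reacted (76% to 91%) and 55% free (30% to 80%), reasoning that "The reacted amount is therefore saturating".

The flask gave 92.3% reacted and 41.5% free.

    substrate + partner → mono adduct + released group (k = 7.20 /M/h)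
    substrate + partner → other mono adduct + released group (k = 2.70 /M/h)
    partner + mono adduct → bis adduct + released group (k = 4.20 /M/h)
    partner + other mono adduct → bis adduct + released group (k = 6.90 /M/h)
    partner + released group ⇌ idle adduct, settled at all times (K = 4.70 /M)

In the flask at 30.0 h, mono adduct and other mono adduct together held 34.6% of the substrate charged, against my stopped share of 37.6%. The second addition of partner to mono adduct kept the substrate in the flask from reacting fully: with the path from partner + mono adduct to bis adduct + released group taken away, >99.9% reacted instead of 92.3%. In the neighbour with 0.34 M of substrate, the shortfall is 1.12, so my stopped share leaves 37.1% and 62.9% reacted; the computed neighbour gave 63.8%.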